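In a one-step world electrophile would become target and nothing else, yet in the dawn run at 8.00 h the electrophile and target together came to 36.1% of the charge. So I took it that the electrophile had a second way out, and I asked how many halvings of it remained before the end.

| setting | dawn | spring | Sunday's | Wednesday's | Tuesday's |
|---|---|---|---|---|---|
| electrophile | 0.083 M | 0.083 M | 0.083 M | 0.083 M | 0.083 M |
| nucleophile | 0.10 M | 0.32 M | 0.0910 M | 0.140 M | 0.210 M |
| remark | run made earlier | run made earlier |  |  |  |
| time |  |  | 15 h | 15 h | 15 h |

| run | time / h | electrophile / % | target / % |
|---|---|---|---|
| dawn | 0.667 | 58.9 | 9.1 |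
| dawn | 1.00 | 48.1 | 12.7 |
| dawn | 2.00 | 30.6 | 18.3 |
| dawn | 4.00 | 16.5 | 24.6 |
| dawn | 8.00 | 6.1 | 30.0 |
| spring | 0.667 | 47.0 | 26.9 |
| spring | 2.00 | 17.8 | 46.5 |
| spring | 4.00 | 6.1 | 56.1 |
| spring | 5.00 | 3.4 | 58.8 |
| spring | 8.00 | 1.0 | 60.8 |

(readings scatter by 0.3 percentage points)

- the numbers in the tables scatter by 0.3 percentage points (one standard deviation)

- part of the electrophile that has reacted at the end, Sunday's
- part of the electrophile that has reacted at the end, Wednesday's
- part of the electrophile that has reacted at the end, Tuesday's
- what raising the concentration of nucleophile from its lowest to its highest value here does to the part of the electrophile that has reacted (changes below 5 percentage points count as none) (it falls / no change / it rises)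

I started with Sunday's flask, which holds the lowest nucleophile, and let the dawn run, nearest in charge, stand in for it. In the dawn run the electrophile went from 16.5% to 6.1% over the last interval, which gives 2.79 h as the late half-life, the time the remaining electrophile takes to halve near the last readings. The interval before gave 2.24 h, so the half-life was lengthening, and I also counted with a cautious 5.57 h.

How much could then remain? From 8.00 h to 15 h there are 2.51 halvings at the first value and 1.26 at the second, so on these counts the 6.1% comes down to 1.07% or 2.55%.

Could that show as a trend? The part reacted cannot pass the whole charge, so the rise from Sunday's to Tuesday's cannot pass what Sunday's leaves, and my higher count of that, 2.55%, is less than the margin of 5 percentage points. I expected no change.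

The forecast gave 98%, 99.3% and 99.8% for Sunday's, Wednesday's and Tuesday's, and no change: “Neither path stops: the electrophile keeps falling, with no sign of a plateau or equilibrium.” Its Sunday's value leaves 2.00%, between my two counts.

The flasks gave 97.6%, 98.9% and 99.7%, with no change: the change was 2.1 points.

    electrophile + nucleophile → acid set free + target (k = 0.0330 /M/min)
    2 electrophile → self-condensation product (k = 0.0810 /M/min)
    nucleophile + acid set free ⇌ protonated nucleophile, settled at all times (K = 520 /M)
    acid set free → by-product carried off (k = 0.130 /min)

In Sunday's flask the electrophile fell from 7.89% at 7.50 h to 2.40% at 15.0 h, an average half-life over that stretch of 4.36 h, which lies between 2.79 h and 5.57 h. Counted from the 5.53% of Wednesday's flask at 7.50 h, these two half-lives leave 0.856% and 2.18%. Electrophile, the limiting reagent there, stood at 1.11% at 15.0 h.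

The readings were generated by integration with constants of no real substance; scatter was added.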